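In tetralin numbering (C1 carries the pendant aryl ring), ring B holds a bare benzylic methylene at C4 beside a C3 whose only substituent is CH2OH. Three carbons of butadiene can therefore supply C4, C3 and the hydroxymethyl carbon, the fourth being cut away later. The key step is a palladium-mediated [4+2] annulation that, in one operation, joins C4a of ring A to C4 and the malonate carbon C2 to C3, closes ring B and sets C3 relative to C1. Its precursor is an (S)-configured diarylmethyl malonate: C1 already bears both aryl groups, ring A carries iodine at C4a ortho to the side chain, and both phenols are benzyl ethers.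

Key step: step 4

Remark 1: compounds 1 and 5 are taken as commercially available, so no protection steps are needed before the key step.
Remark 2: the chiral diene in step 3, Ph-bod* (2,5-diphenylbicyclo[2.2.2]octa-2,5-diene), is used as the enantiomer that delivers the aryl group to the Re face of the benzylidene carbon.

Step 1
Reactants: 1 3-benzyloxy-4-methoxybenzaldehyde (O-benzylisovanillin)
Product: 2 5-benzyloxy-2-iodo-4-methoxybenzaldehyde
Conditions: I2 (1.05 equiv), CF3CO2Ag (1.05 equiv), CH2Cl2, rt, dark
Reagents that add atoms: iodine, II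
Why: Electrophilic aromatic iodination by the trifluoroacetyl hypoiodite formed from I2 and CF3CO2Ag should go para to the benzyloxy group (C6 of 1), because the methoxy group is tied up in conjugation with the para formyl group and the other position ortho to benzyloxy is flanked by two substituents, the same site selectivity that veratraldehyde shows.

Step 2
Reactants: 2 5-benzyloxy-2-iodo-4-methoxybenzaldehyde; 3 dimethyl malonate
Product: 4 dimethyl 2-(5-benzyloxy-2-iodo-4-methoxybenzylidene)malonate
Conditions: piperidine (0.1 equiv), AcOH (0.1 equiv), toluene, reflux, Dean–Stark trap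
Reagents that add atoms: none
Why: Knoevenagel condensation under piperidinium acetate catalysis, driven by azeotropic removal of water, should give the arylidene malonate, which has no alkene geometry to control because the two ester groups are identical.

Step 3
Reactants: 4 dimethyl 2-(5-benzyloxy-2-iodo-4-methoxybenzylidene)malonate; 5 (4-benzyloxy-3-methoxyphenyl)boronic acid
Product: 6 dimethyl 2-[(S)-(4-benzyloxy-3-methoxyphenyl)(5-benzyloxy-2-iodo-4-methoxyphenyl)methyl]malonate
Conditions: [RhCl(C2H4)2]2 (2.5 mol %), Ph-bod* (5.5 mol %, whichever enantiomer leads to 6), KOH (0.1 equiv), 5 (2 equiv), dioxane/H2O 10:1, 40 °C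
Reagents that add atoms: none
Why: Hayashi–Miyaura 1,4-addition, in which the aryl group of 5 passes from boron to the diene-bound monovalent rhodium hydroxide and inserts the doubly activated C=C of 4 inside the chiral pocket of the diene, so that delivery to the Re face of the benzylidene carbon (priorities iodoaryl > C(CO2Me)2 > H) sets C1 as S, after which water protonates the rhodium enolate, while oxidative addition of the aryl iodide to the diene-bound rhodium should be too slow at 40 °C to interfere.

Step 4
Reactants: 6 dimethyl 2-[(S)-(4-benzyloxy-3-methoxyphenyl)(5-benzyloxy-2-iodo-4-methoxyphenyl)methyl]malonate; 7 buta-1,3-diene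
Product: 8 dimethyl (1S,3S)-7-benzyloxy-1-(4-benzyloxy-3-methoxyphenyl)-6-methoxy-3-vinyl-3,4-dihydronaphthalene-2,2(1H)-dicarboxylate (C1 aryl and C3 vinyl cis)
Conditions: Pd(OAc)2 (5 mol %), PPh3 (5 mol %), n-Bu4NCl (1 equiv), Na2CO3 (3 equiv), 7 (5 equiv), DMF, 80 °C, sealed vessel
Reagents that add atoms: none
Why: Zerovalent palladium, formed in the flask from Pd(OAc)2 and PPh3, inserts into the C4a–I bond of 6, the arylpalladium iodide adds across one terminal C=C of butadiene (forming C4a–C4) to give a pi-allylpalladium unit that spans C3 and the two carbons of the future vinyl group, and the carbonate-generated malonate anion at C2 attacks that unit on the face away from the metal (forming C2–C3) and releases zerovalent palladium. The closest known reaction type is the Larock carboannulation of 1,3-dienes by aryl iodides that carry an ortho malonate side chain, a Heck-type carbopalladation joined to a Tsuji–Trost alkylation. Ring B closes in a 6-exo mode with respect to the allyl unit, because attack at the proximal terminus C3 gives the six-membered ring and attack at the distal terminus would give an eight-membered one. The new C3 centre is controlled by C1: the two faces of the allyl unit interconvert by pi–sigma–pi isomerisation through its unsubstituted terminus, and the preferred chair-like transition state has the C1–H bond in the plane of the malonate anion (least 1,3-allylic strain), the C1 aryl group pseudo-equatorial and the allyl residue on C3 pseudo-equatorial, which places vinyl cis to aryl (3S). The step needs diene insertion to outrun C–H arylation of the pendant ring and telomerisation of butadiene by the malonate, which excess diene, chloride and a low phosphine loading should secure, and it needs C- rather than O-alkylation, which the soft malonate carbon provides; C1 is not enolisable and stays S.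

Step 5
Reactants: 8 dimethyl (1S,3S)-7-benzyloxy-1-(4-benzyloxy-3-methoxyphenyl)-6-methoxy-3-vinyl-3,4-dihydronaphthalene-2,2(1H)-dicarboxylate
Product: 9 methyl (1S,3S)-7-benzyloxy-1-(4-benzyloxy-3-methoxyphenyl)-6-methoxy-3-vinyl-1,2,3,4-tetrahydronaphthalene-2-carboxylate (mixture of C2 epimers)
Conditions: LiCl (3 equiv), H2O (2 equiv), DMSO, 150 °C
Reagents that add atoms: none
Why: Krapcho dealkoxycarbonylation, in which chloride attacks the unhindered O-methyl carbon by SN2, the carboxylate loses CO2 and water protonates the ester enolate, creates C2 without control (protonation anti to the two flanking groups would favour the all-cis epimer), which step 6 corrects.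

Step 6
Reactants: 9 methyl (1S,3S)-7-benzyloxy-1-(4-benzyloxy-3-methoxyphenyl)-6-methoxy-3-vinyl-1,2,3,4-tetrahydronaphthalene-2-carboxylate (mixture of C2 epimers)
Product: 10 methyl (1S,2S,3S)-7-benzyloxy-1-(4-benzyloxy-3-methoxyphenyl)-6-methoxy-3-vinyl-1,2,3,4-tetrahydronaphthalene-2-carboxylate (ester trans to aryl and to vinyl)
Conditions: NaOMe (0.3 equiv), MeOH/THF, 50 °C
Reagents that add atoms: none
Why: Base-mediated epimerisation through the ester enolate puts C2, the only enolisable centre, under thermodynamic control, and the ester should settle trans to both the C1 aryl and the C3 vinyl group (2S) because only that epimer has a half-chair with all three substituents pseudo-equatorial.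

Step 7
Reactants: 10 methyl (1S,2S,3S)-7-benzyloxy-1-(4-benzyloxy-3-methoxyphenyl)-6-methoxy-3-vinyl-1,2,3,4-tetrahydronaphthalene-2-carboxylate
Product: 12 methyl (1S,2R,3R)-7-benzyloxy-1-(4-benzyloxy-3-methoxyphenyl)-3-formyl-6-methoxy-1,2,3,4-tetrahydronaphthalene-2-carboxylate, via vicinal diol 11 (not isolated)
Conditions: OsO4 (2 mol %), NaIO4 (4 equiv), 2,6-lutidine (2 equiv), dioxane/H2O 3:1, rt
Reagents that add atoms: osmium tetroxide, O=[Os](=O)(=O)=O; sodium periodate, [Na+].[O-]I(=O)(=O)=O
Why: Lemieux–Johnson oxidation, in which OsO4 dihydroxylates the only alkene and NaIO4 cleaves the diol while returning the osmium to its tetroxide with 2,6-lutidine holding back over-oxidation, should leave intact the electron-rich rings that ozone could attack, and C3, now alpha to the formyl group, already holds its thermodynamically preferred pseudo-equatorial configuration.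

Step 8
Reactants: 12 methyl (1S,2R,3R)-7-benzyloxy-1-(4-benzyloxy-3-methoxyphenyl)-3-formyl-6-methoxy-1,2,3,4-tetrahydronaphthalene-2-carboxylate
Product: 13 [(1S,2R,3R)-7-benzyloxy-1-(4-benzyloxy-3-methoxyphenyl)-6-methoxy-1,2,3,4-tetrahydronaphthalene-2,3-diyl]dimethanol
Conditions: LiAlH4 (3 equiv), THF, 0 °C to rt
Reagents that add atoms: none
Why: Hydride reduction with LiAlH4 should take the aldehyde and the methyl ester to the two primary alcohols at low temperature faster than enolisation, so C2 and C3 are retained and the benzyl ethers are untouched.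

Step 9
Reactants: 13 [(1S,2R,3R)-7-benzyloxy-1-(4-benzyloxy-3-methoxyphenyl)-6-methoxy-1,2,3,4-tetrahydronaphthalene-2,3-diyl]dimethanol
Product: 14 (+)-isolariciresinol
Conditions: H2 (1 atm), 10 % Pd/C, MeOH/EtOAc, rt
Reagents that add atoms: none
Why: Catalytic hydrogenolysis should cleave the two aryl benzyl ethers at their benzylic C–O bonds, since the molecule has no other hydrogenolysable bond or reducible group and the three stereocentres are not affected.

Compound list
1 | 3-benzyloxy-4-methoxybenzaldehyde (O-benzylisovanillin) | COc1ccc(C=O)cc1OCc1ccccc1 | starting material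
2 | 5-benzyloxy-2-iodo-4-methoxybenzaldehyde | COc1cc(I)c(C=O)cc1OCc1ccccc1 | intermediate
3 | dimethyl malonate | COC(=O)CC(=O)OC | starting material
4 | dimethyl 2-(5-benzyloxy-2-iodo-4-methoxybenzylidene)malonate | COC(=O)C(=Cc1cc(OCc2ccccc2)c(OC)cc1I)C(=O)OC | intermediate
5 | (4-benzyloxy-3-methoxyphenyl)boronic acid | COc1cc(B(O)O)ccc1OCc1ccccc1 | starting material
6 | dimethyl 2-[(S)-(4-benzyloxy-3-methoxyphenyl)(5-benzyloxy-2-iodo-4-methoxyphenyl)methyl]malonate | COc1cc([C@H](C(C(=O)OC)C(=O)OC)c2cc(OCc3ccccc3)c(OC)cc2I)ccc1OCc1ccccc1 | intermediate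
7 | buta-1,3-diene | C=CC=C | starting material
8 | dimethyl (1S,3S)-7-benzyloxy-1-(4-benzyloxy-3-methoxyphenyl)-6-methoxy-3-vinyl-3,4-dihydronaphthalene-2,2(1H)-dicarboxylate | COc1cc([C@H]2c3cc(OCc4ccccc4)c(OC)cc3C[C@@H](C=C)C2(C(=O)OC)C(=O)OC)ccc1OCc1ccccc1 | intermediate
9 | methyl (1S,3S)-7-benzyloxy-1-(4-benzyloxy-3-methoxyphenyl)-6-methoxy-3-vinyl-1,2,3,4-tetrahydronaphthalene-2-carboxylate, mixture of C2 epimers | COc1cc([C@H]2c3cc(OCc4ccccc4)c(OC)cc3C[C@@H](C=C)C2C(=O)OC)ccc1OCc1ccccc1 | intermediate
10 | methyl (1S,2S,3S)-7-benzyloxy-1-(4-benzyloxy-3-methoxyphenyl)-6-methoxy-3-vinyl-1,2,3,4-tetrahydronaphthalene-2-carboxylate | COc1cc([C@H]2c3cc(OCc4ccccc4)c(OC)cc3C[C@@H](C=C)[C@@H]2C(=O)OC)ccc1OCc1ccccc1 | intermediate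
11 | methyl (1S,2R,3R)-7-benzyloxy-1-(4-benzyloxy-3-methoxyphenyl)-3-(1,2-dihydroxyethyl)-6-methoxy-1,2,3,4-tetrahydronaphthalene-2-carboxylate, carbinol configuration open, not isolated | COc1cc([C@H]2c3cc(OCc4ccccc4)c(OC)cc3C[C@@H](C(O)CO)[C@@H]2C(=O)OC)ccc1OCc1ccccc1 | intermediate
12 | methyl (1S,2R,3R)-7-benzyloxy-1-(4-benzyloxy-3-methoxyphenyl)-3-formyl-6-methoxy-1,2,3,4-tetrahydronaphthalene-2-carboxylate | COc1cc([C@H]2c3cc(OCc4ccccc4)c(OC)cc3C[C@@H](C=O)[C@@H]2C(=O)OC)ccc1OCc1ccccc1 | intermediate
13 | [(1S,2R,3R)-7-benzyloxy-1-(4-benzyloxy-3-methoxyphenyl)-6-methoxy-1,2,3,4-tetrahydronaphthalene-2,3-diyl]dimethanol | COc1cc([C@H]2c3cc(OCc4ccccc4)c(OC)cc3C[C@@H](CO)[C@@H]2CO)ccc1OCc1ccccc1 | intermediate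
14 | (+)-isolariciresinol, [(1S,2R,3R)-7-hydroxy-1-(4-hydroxy-3-methoxyphenyl)-6-methoxy-1,2,3,4-tetrahydronaphthalene-2,3-diyl]dimethanol | COc1cc([C@H]2c3cc(O)c(OC)cc3C[C@@H](CO)[C@@H]2CO)ccc1O | target

Total step count: 9
Longest linear sequence: 9 steps (1 to 14)

Steps most likely to fail

Step 4. The ring closure may show poor facial selectivity at the allyl terminus: the geminal esters at C2 flank a pseudo-equatorial C3 substituent on both sides and weaken the equatorial bias, so vinyl could form trans as well as cis to the C1 aryl group. The fallback replaces kinetic by thermodynamic control of C3; it sets out from 6 and comes back at 12. The annulation is run unchanged and 8 is carried on together with its C3 epimer, dimethyl (1S,3R)-7-benzyloxy-1-(4-benzyloxy-3-methoxyphenyl)-6-methoxy-3-vinyl-3,4-dihydronaphthalene-2,2(1H)-dicarboxylate F1. LiCl in wet DMSO at 150 °C then gives 9 mixed with the C3-epimeric monoesters, methyl (1S,3R)-7-benzyloxy-1-(4-benzyloxy-3-methoxyphenyl)-6-methoxy-3-vinyl-1,2,3,4-tetrahydronaphthalene-2-carboxylate F2. The base step is postponed and the alkenes are cleaved at once with OsO4 and NaIO4, through the vicinal diols F3 (not isolated), to the 3-formyl esters F4 as a mixture at C2 and C3. NaOMe in degassed MeOH then equilibrates both enolisable centres (C2 alpha to the ester, C3 alpha to the aldehyde) against the fixed C1 centre. The all-pseudo-equatorial isomer that should result is 12.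

Step 3. Aryl transfer may stall or lose enantiocontrol at the twisted ortho-iodo acceptor, while hydroxide-driven retro-Knoevenagel cleavage of 4 and protodeboronation of 5 consume the partners. The fallback replaces asymmetric catalysis by resolution; it sets out from 4 and comes back at 6. (4-Benzyloxy-3-methoxyphenyl)magnesium bromide F5 is made from commercial 1-benzyloxy-4-bromo-2-methoxybenzene and magnesium in THF and added to 4 at −40 °C with CuI (10 mol %). Arylidene malonates accept aryl Grignard reagents in the 1,4-sense, and magnesium–iodine exchange at the electron-rich aryl iodide should be slow at this temperature, so the racemic adduct dimethyl 2-[(4-benzyloxy-3-methoxyphenyl)(5-benzyloxy-2-iodo-4-methoxyphenyl)methyl]malonate F6 should result. Preparative chromatography on a chiral stationary phase then separates 6 from its mirror image, the (R)-configured malonate F7.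

Step 5. Demethylation may be sluggish at the crowded quaternary diester, so that long heating degrades the material (chloride attack on aryl methyl ethers) before decarboxylation is complete. The fallback replaces alkyl–oxygen by acyl–oxygen cleavage; it sets out from 8 and comes back at 9. KOH in aqueous EtOH at reflux saponifies both esters to (1S,3S)-7-benzyloxy-1-(4-benzyloxy-3-methoxyphenyl)-6-methoxy-3-vinyl-3,4-dihydronaphthalene-2,2(1H)-dicarboxylic acid F8. Heating in pyridine at 110 °C expels carbon dioxide and gives (1S,3S)-7-benzyloxy-1-(4-benzyloxy-3-methoxyphenyl)-6-methoxy-3-vinyl-1,2,3,4-tetrahydronaphthalene-2-carboxylic acid F9 as a mixture of C2 epimers. MeI and K2CO3 in DMF re-form the methyl ester, which is 9.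

Further compounds
F1 | step 4 | dimethyl (1S,3R)-7-benzyloxy-1-(4-benzyloxy-3-methoxyphenyl)-6-methoxy-3-vinyl-3,4-dihydronaphthalene-2,2(1H)-dicarboxylate | COc1cc([C@H]2c3cc(OCc4ccccc4)c(OC)cc3C[C@H](C=C)C2(C(=O)OC)C(=O)OC)ccc1OCc1ccccc1
F2 | step 4 | methyl (1S,3R)-7-benzyloxy-1-(4-benzyloxy-3-methoxyphenyl)-6-methoxy-3-vinyl-1,2,3,4-tetrahydronaphthalene-2-carboxylate, mixture of C2 epimers | COc1cc([C@H]2c3cc(OCc4ccccc4)c(OC)cc3C[C@H](C=C)C2C(=O)OC)ccc1OCc1ccccc1
F3 | step 4 | methyl (1S)-7-benzyloxy-1-(4-benzyloxy-3-methoxyphenyl)-3-(1,2-dihydroxyethyl)-6-methoxy-1,2,3,4-tetrahydronaphthalene-2-carboxylate, mixture at C2, C3 and the carbinol carbon, not isolated | COc1cc([C@H]2c3cc(OCc4ccccc4)c(OC)cc3CC(C(O)CO)C2C(=O)OC)ccc1OCc1ccccc1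
F4 | step 4 | methyl (1S)-7-benzyloxy-1-(4-benzyloxy-3-methoxyphenyl)-3-formyl-6-methoxy-1,2,3,4-tetrahydronaphthalene-2-carboxylate, mixture at C2 and C3 | COc1cc([C@H]2c3cc(OCc4ccccc4)c(OC)cc3CC(C=O)C2C(=O)OC)ccc1OCc1ccccc1
F5 | step 3 | (4-benzyloxy-3-methoxyphenyl)magnesium bromide | COc1cc([Mg]Br)ccc1OCc1ccccc1
F6 | step 3 | racemic dimethyl 2-[(4-benzyloxy-3-methoxyphenyl)(5-benzyloxy-2-iodo-4-methoxyphenyl)methyl]malonate | COc1cc(C(C(C(=O)OC)C(=O)OC)c2cc(OCc3ccccc3)c(OC)cc2I)ccc1OCc1ccccc1
F7 | step 3 | dimethyl 2-[(R)-(4-benzyloxy-3-methoxyphenyl)(5-benzyloxy-2-iodo-4-methoxyphenyl)methyl]malonate | COc1cc([C@@H](C(C(=O)OC)C(=O)OC)c2cc(OCc3ccccc3)c(OC)cc2I)ccc1OCc1ccccc1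
F8 | step 5 | (1S,3S)-7-benzyloxy-1-(4-benzyloxy-3-methoxyphenyl)-6-methoxy-3-vinyl-3,4-dihydronaphthalene-2,2(1H)-dicarboxylic acid | COc1cc([C@H]2c3cc(OCc4ccccc4)c(OC)cc3C[C@@H](C=C)C2(C(=O)O)C(=O)O)ccc1OCc1ccccc1
F9 | step 5 | (1S,3S)-7-benzyloxy-1-(4-benzyloxy-3-methoxyphenyl)-6-methoxy-3-vinyl-1,2,3,4-tetrahydronaphthalene-2-carboxylic acid, mixture of C2 epimers | COc1cc([C@H]2c3cc(OCc4ccccc4)c(OC)cc3C[C@@H](C=C)C2C(=O)O)ccc1OCc1ccccc1
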